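**Plan**

- Retrosynthesis of (R)-α-tocotrienol: first the C6 silyl ether, then the C2'–C3' bond of the side chain, which gives the C2' iodide 13 and the C14 (1E,5E)-vinyl iodide 20. Next, O1–C2 and C1'–C2' of the chroman-2-ylacetate 11 are cut together, back to alkenyl phenol 8, CO and methanol. Last, C4–C4a is cut, back to trimethylhydroquinone and methyl vinyl ketone.
- Enabling feature (chroman numbering O1, C2–C4, C4a, C5–C8, C8a; chain C1' onward from C2): C2 carries O1, a methyl, C3 and C1' and no hydrogen. Palladium delivered to C1' by oxypalladation therefore has no β-hydrogen and can take up CO.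
- Forward: the benzene ring is bought; the dihydropyran ring (O1, C2, C3, C4, C4a, C8a) closes in step 5; the chain is joined at C2'–C3' in step 11 by a B-alkyl Suzuki–Miyaura coupling; the phenol is freed last.
- Stereochemistry: C2 (R in the target) is set in step 5 by the chiral bis(oxazoline) ligand on palladium. The 7'E alkene comes with geranyl bromide; the 3'E alkene comes from syn carboalumination–iodination (step 10) and a stereoretentive coupling.

Key step: step 5

**Remarks**

- Ligand: (S,S)-Bn-BOXAX is 2,2'-bis[(4S)-4-benzyl-4,5-dihydrooxazol-2-yl]-1,1'-binaphthyl with (S) axis. It is a known ligand made separately from a 1-bromo-2-naphthoic acid derivative and (S)-phenylalaninol, is used in substoichiometric amount and is not counted in the step total.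
- Assumption: the (S,S)-ligand is taken to deliver the phenol oxygen to the alkene face that gives (S)-11; should the sense be the reverse, the (R,R)-ligand is used instead.
- The descriptor at C2 changes from S (11–13) to R (21–24) only because the CIP ranks of C1' and C3 swap; the spatial arrangement is the same throughout.
- Short-lived ionic and catalyst-bound species are described in the Why lines and carry no number; discrete compounds made and consumed in the flask are numbered.

**Route**

Step 1
Reactants: 1 trimethylhydroquinone; 2 methyl vinyl ketone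
Product: 4 (±)-2-methoxy-2,5,7,8-tetramethylchroman-6-ol, via keto hydroquinone 3 (not isolated)
Conditions: HC(OMe)3, MeOH, H2SO4 (cat.), 0 °C to rt
Reagents that add atoms: trimethyl orthoformate, COC(OC)OC
Why: Acid-catalysed Friedel–Crafts-type Michael addition of the electron-rich arene occurs at its only unsubstituted carbon, and the ketone of 3 is then trapped by the neighbouring phenol and methanol as the cyclic mixed ketal, which leaves a single free phenol for the next step.

Step 2
Reactants: 4 (±)-2-methoxy-2,5,7,8-tetramethylchroman-6-ol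
Product: 5 (±)-tert-butyl[(2-methoxy-2,5,7,8-tetramethylchroman-6-yl)oxy]dimethylsilane
Conditions: TBSCl, imidazole, DMF, 50 °C
Reagents that add atoms: tert-butyldimethylsilyl chloride, CC(C)(C)[Si](C)(C)Cl
Why: Imidazole-promoted O-silylation of the only hydroxyl group should proceed on warming despite the two flanking methyl groups, which in turn make the aryl silyl ether robust in the later steps.

Step 3
Reactants: 5 (±)-tert-butyl[(2-methoxy-2,5,7,8-tetramethylchroman-6-yl)oxy]dimethylsilane
Product: 6 (±)-6-(tert-butyldimethylsilyloxy)-2,5,7,8-tetramethylchroman-2-ol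
Conditions: 0.5 M HCl (aq), THF, rt
Reagents that add atoms: water, O
Why: Acid-catalysed ketal hydrolysis through a tertiary oxocarbenium ion is far faster than protodesilylation of a hindered aryl silyl ether, so only the methoxy group should be exchanged for hydroxyl.

Step 4
Reactants: 6 (±)-6-(tert-butyldimethylsilyloxy)-2,5,7,8-tetramethylchroman-2-ol
Product: 8 4-(tert-butyldimethylsilyloxy)-3,5,6-trimethyl-2-(3-methylbut-3-en-1-yl)phenol, via open-chain keto phenol 7 (not isolated)
Conditions: MePPh3Br (3.5 equiv), KN(SiMe3)2 (3.3 equiv), THF, 0 °C; then 6, 0 to 60 °C; NH4Cl (aq)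
Reagents that add atoms: methyltriphenylphosphonium bromide, C[P+](c1ccccc1)(c1ccccc1)c1ccccc1.[Br-]
Why: Wittig methylenation of a lactol: the first equivalent of ylide deprotonates 6, the lactolate opens to the keto phenoxide form of 7, and further ylide converts its unhindered methyl ketone into the 1,1-disubstituted alkene while the phenoxide stays inert.

Step 5
Reactants: 8 4-(tert-butyldimethylsilyloxy)-3,5,6-trimethyl-2-(3-methylbut-3-en-1-yl)phenol; 9 carbon monoxide; 10 methanol
Product: 11 methyl (S)-2-[6-(tert-butyldimethylsilyloxy)-2,5,7,8-tetramethylchroman-2-yl]acetate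
Conditions: Pd(OCOCF3)2 (10 mol %), (S,S)-Bn-BOXAX (40 mol %), p-benzoquinone (4 equiv), CO (1 atm), MeOH, rt
Reagents that add atoms: carbon monoxide 9, [C-]#[O+]; methanol 10, CO
Why: The cationic complex of divalent palladium with the chiral bis(oxazoline) binds the 1,1-disubstituted alkene of 8, the free phenol oxygen adds to the internal alkene carbon (oxypalladation), and the primary alkylpalladium formed at C1' inserts CO to an acylpalladium that methanol cleaves to the methyl ester, after which p-benzoquinone returns zerovalent palladium to the divalent state. The closest known reaction type is the enantioselective domino Wacker cyclisation–alkoxycarbonylation of ortho-homoallyl phenols to chroman-2-ylacetates. The dihydropyran ring (O1, C2, C3, C4, C4a, C8a) closes in the 6-exo-trig mode by formation of O1–C2. The single new stereocenter C2 is under catalyst control, the binaphthyl bis(oxazoline) differentiating the two alkene faces so that (S)-11 is expected. The step needs Markovnikov regioselectivity, secured by the methyl-bearing internal carbon, and it needs the alkylpalladium to escape β-hydride elimination, secured by the fully substituted C2 next to C1'. The silyl ether at C6 leaves the C8a hydroxyl as the only nucleophile and keeps the hydroquinone core from being oxidised by the quinone.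

Step 6
Reactants: 11 methyl (S)-2-[6-(tert-butyldimethylsilyloxy)-2,5,7,8-tetramethylchroman-2-yl]acetate
Product: 12 (S)-2-[6-(tert-butyldimethylsilyloxy)-2,5,7,8-tetramethylchroman-2-yl]ethanol
Conditions: iBu2AlH (2.5 equiv), CH2Cl2, −78 to 0 °C; potassium sodium tartrate (aq)
Reagents that add atoms: none
Why: Hydride reduction of the ester through the aldehyde should give the primary alcohol, and at low temperature neither the hindered aryl silyl ether nor the quaternary C2 is touched.

Step 7
Reactants: 12 (S)-2-[6-(tert-butyldimethylsilyloxy)-2,5,7,8-tetramethylchroman-2-yl]ethanol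
Product: 13 (S)-tert-butyl{[2-(2-iodoethyl)-2,5,7,8-tetramethylchroman-6-yl]oxy}dimethylsilane
Conditions: I2, PPh3, imidazole, CH2Cl2, 0 °C to rt
Reagents that add atoms: iodine, II
Why: Appel-type iodination activates the primary alcohol as an alkoxyphosphonium ion that iodide displaces in an SN2 step at C2', two bonds away from the stereocenter.

Step 8
Reactants: 14 geranyl bromide; 15 1-(trimethylsilyl)propyne
Product: 17 (E)-(6,10-dimethylundeca-5,9-dien-1-yn-1-yl)trimethylsilane, via 3-lithio-1-(trimethylsilyl)propyne 16 (not isolated)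
Conditions: 15, n-BuLi, THF, −78 to −20 °C; then 14, −78 °C to rt
Reagents that add atoms: none
Why: Propargylic lithiation followed by SN2 alkylation at the primary allylic bromide should join the two pieces, the silyl group blocking the alkyne terminus and favouring the propargyl over the allenyl product, with the E alkene of the geranyl unit unchanged.

Step 9
Reactants: 17 (E)-(6,10-dimethylundeca-5,9-dien-1-yn-1-yl)trimethylsilane
Product: 18 (E)-6,10-dimethylundeca-5,9-dien-1-yne
Conditions: K2CO3 (cat.), MeOH, rt
Reagents that add atoms: none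
Why: Base-catalysed methanolysis (protodesilylation) cleaves only the silicon–alkynyl bond and leaves both alkenes alone.

Step 10
Reactants: 18 (E)-6,10-dimethylundeca-5,9-dien-1-yne
Product: 20 (1E,5E)-1-iodo-2,6,10-trimethylundeca-1,5,9-triene, via alkenyldimethylalane 19 (not isolated)
Conditions: Me3Al (2 equiv), Cp2ZrCl2 (25 mol %), CH2Cl2, 0 °C to rt; then I2, THF, −30 to 0 °C
Reagents that add atoms: trimethylaluminium, C[Al](C)C; iodine, II
Why: Negishi zirconium-catalysed carboalumination adds methyl and aluminium syn across the terminal alkyne with aluminium on the terminal carbon, and iodine replaces aluminium with retention, so the new trisubstituted alkene is E while the existing alkenes do not react.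

Step 11
Reactants: 13 (S)-tert-butyl{[2-(2-iodoethyl)-2,5,7,8-tetramethylchroman-6-yl]oxy}dimethylsilane; 20 (1E,5E)-1-iodo-2,6,10-trimethylundeca-1,5,9-triene
Product: 23 tert-butyldimethyl{[(R)-2,5,7,8-tetramethyl-2-((3E,7E)-4,8,12-trimethyltrideca-3,7,11-trien-1-yl)chroman-6-yl]oxy}silane, via alkyllithium 21 (not isolated), via lithium alkylborate 22 (not isolated)
Conditions: 13, t-BuLi (2.1 equiv), Et2O, −78 °C; B-methoxy-9-BBN, THF, −78 °C to rt; then 20, PdCl2(dppf) (5 mol %), AsPh3 (10 mol %), K3PO4 (3 M aq), DMF, rt
Reagents that add atoms: none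
Why: B-alkyl Suzuki–Miyaura coupling: lithium–iodine exchange and capture on boron give a borate that transfers its primary alkyl group to the alkenylpalladium iodide formed from 20 by oxidative addition, and reductive elimination forms C2'–C3' with retention of the E geometry and without involving C2.

Step 12
Reactants: 23 tert-butyldimethyl{[(R)-2,5,7,8-tetramethyl-2-((3E,7E)-4,8,12-trimethyltrideca-3,7,11-trien-1-yl)chroman-6-yl]oxy}silane
Product: 24 (R)-2,5,7,8-tetramethyl-2-[(3E,7E)-4,8,12-trimethyltrideca-3,7,11-trien-1-yl]chroman-6-ol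
Conditions: Bu4NF, AcOH, THF, 0 °C to rt, argon
Reagents that add atoms: none
Why: Fluoride-induced cleavage of the aryl silyl ether is driven by the strong silicon–fluorine bond, and buffering with acetic acid under argon should protect the electron-rich chromanol from base-promoted air oxidation while the triene is inert.

**Compound list**

1 | trimethylhydroquinone (2,3,5-trimethylbenzene-1,4-diol) | Cc1cc(O)c(C)c(C)c1O | starting material
2 | methyl vinyl ketone (but-3-en-2-one) | CC(=O)C=C | starting material
3 | 4-(2,5-dihydroxy-3,4,6-trimethylphenyl)butan-2-one (keto hydroquinone) | CC(=O)CCc1c(C)c(O)c(C)c(C)c1O | intermediate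
4 | (±)-2-methoxy-2,5,7,8-tetramethylchroman-6-ol | COC1(C)CCc2c(C)c(O)c(C)c(C)c2O1 | intermediate
5 | (±)-tert-butyl[(2-methoxy-2,5,7,8-tetramethylchroman-6-yl)oxy]dimethylsilane | COC1(C)CCc2c(C)c(O[Si](C)(C)C(C)(C)C)c(C)c(C)c2O1 | intermediate
6 | (±)-6-(tert-butyldimethylsilyloxy)-2,5,7,8-tetramethylchroman-2-ol | CC1(O)CCc2c(C)c(O[Si](C)(C)C(C)(C)C)c(C)c(C)c2O1 | intermediate
7 | 4-[5-(tert-butyldimethylsilyloxy)-2-hydroxy-3,4,6-trimethylphenyl]butan-2-one (open-chain tautomer of 6, present as its phenoxide) | CC(=O)CCc1c(C)c(O[Si](C)(C)C(C)(C)C)c(C)c(C)c1O | intermediate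
8 | 4-(tert-butyldimethylsilyloxy)-3,5,6-trimethyl-2-(3-methylbut-3-en-1-yl)phenol | C=C(C)CCc1c(C)c(O[Si](C)(C)C(C)(C)C)c(C)c(C)c1O | intermediate
9 | carbon monoxide | [C-]#[O+] | starting material
10 | methanol | CO | starting material
11 | methyl (S)-2-[6-(tert-butyldimethylsilyloxy)-2,5,7,8-tetramethylchroman-2-yl]acetate | COC(=O)C[C@]1(C)CCc2c(C)c(O[Si](C)(C)C(C)(C)C)c(C)c(C)c2O1 | intermediate
12 | (S)-2-[6-(tert-butyldimethylsilyloxy)-2,5,7,8-tetramethylchroman-2-yl]ethanol | OCC[C@]1(C)CCc2c(C)c(O[Si](C)(C)C(C)(C)C)c(C)c(C)c2O1 | intermediate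
13 | (S)-tert-butyl{[2-(2-iodoethyl)-2,5,7,8-tetramethylchroman-6-yl]oxy}dimethylsilane | ICC[C@]1(C)CCc2c(C)c(O[Si](C)(C)C(C)(C)C)c(C)c(C)c2O1 | intermediate
14 | geranyl bromide ((E)-1-bromo-3,7-dimethylocta-2,6-diene) | CC(C)=CCC/C(C)=C/CBr | starting material
15 | 1-(trimethylsilyl)propyne | CC#C[Si](C)(C)C | starting material
16 | 3-lithio-1-(trimethylsilyl)propyne | [Li]CC#C[Si](C)(C)C | intermediate
17 | (E)-(6,10-dimethylundeca-5,9-dien-1-yn-1-yl)trimethylsilane | CC(C)=CCC/C(C)=C/CCC#C[Si](C)(C)C | intermediate
18 | (E)-6,10-dimethylundeca-5,9-dien-1-yne | CC(C)=CCC/C(C)=C/CCC#C | intermediate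
19 | dimethyl[(1E,5E)-2,6,10-trimethylundeca-1,5,9-trien-1-yl]alane | CC(C)=CCC/C(C)=C/CC/C(C)=C/[Al](C)C | intermediate
20 | (1E,5E)-1-iodo-2,6,10-trimethylundeca-1,5,9-triene | CC(C)=CCC/C(C)=C/CC/C(C)=C/I | intermediate
21 | (R)-{2-[6-(tert-butyldimethylsilyloxy)-2,5,7,8-tetramethylchroman-2-yl]ethyl}lithium | [Li]CC[C@]1(C)CCc2c(C)c(O[Si](C)(C)C(C)(C)C)c(C)c(C)c2O1 | intermediate
22 | lithium (R)-9-{2-[6-(tert-butyldimethylsilyloxy)-2,5,7,8-tetramethylchroman-2-yl]ethyl}-9-methoxy-9-boratabicyclo[3.3.1]nonane | [Li+].CO[B-]1(CC[C@]2(C)CCc3c(C)c(O[Si](C)(C)C(C)(C)C)c(C)c(C)c3O2)C2CCCC1CCC2 | intermediate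
23 | tert-butyldimethyl{[(R)-2,5,7,8-tetramethyl-2-((3E,7E)-4,8,12-trimethyltrideca-3,7,11-trien-1-yl)chroman-6-yl]oxy}silane | CC(C)=CCC/C(C)=C/CC/C(C)=C/CC[C@]1(C)CCc2c(C)c(O[Si](C)(C)C(C)(C)C)c(C)c(C)c2O1 | intermediate
24 | (R)-2,5,7,8-tetramethyl-2-[(3E,7E)-4,8,12-trimethyltrideca-3,7,11-trien-1-yl]chroman-6-ol ((R)-α-tocotrienol, CID5282347) | CC(C)=CCC/C(C)=C/CC/C(C)=C/CC[C@]1(C)CCc2c(C)c(O)c(C)c(C)c2O1 | target

**Step count and risks**

Total: 12 steps. Longest linear sequence: 9 steps (steps 1–7, 11, 12); the side-chain branch (steps 8–10) has 3 steps.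

Steps most likely to fail:

1. Step 5. The ligand may discriminate the two alkene faces less well with the silyl ether substrate than hoped, so that 11 is formed with insufficient enantiomeric purity. The fallback is a classical resolution that sets out from 11 and returns to 11. Compound 11 is heated with KOH in aqueous methanol under argon, which hydrolyses the ester and also removes the aryl silyl group. This gives (S)-enriched (S)-2-(6-hydroxy-2,5,7,8-tetramethylchroman-2-yl)acetic acid F1. The acid is crystallised to diastereomeric purity as its salt with (S)-1-phenylethylamine, (S)-1-phenylethylammonium (S)-2-(6-hydroxy-2,5,7,8-tetramethylchroman-2-yl)acetate F2; the (R)-amine is taken if its salt with the (S)-acid proves the less soluble one. Dilute HCl returns F1, now enantiopure. Fischer esterification (MeOH, H2SO4 cat., reflux) gives methyl (S)-2-(6-hydroxy-2,5,7,8-tetramethylchroman-2-yl)acetate F3, and silylation as in step 2 (TBSCl, imidazole, DMF) comes back to 11.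

2. Step 11. Lithium–iodine exchange may be unclean (Wurtz coupling, protonation of the alkyllithium), and transfer of the alkyl group from boron to palladium may be slower than protodeboronation, so that 13 is consumed without forming C2'–C3'. The fallback replaces the lithium and boron intermediates by an organozinc reagent; it sets out from 13 and returns at 23. Direct insertion of activated Zn dust into 13 (LiCl, THF, 40 °C) gives (S)-{2-[6-(tert-butyldimethylsilyloxy)-2,5,7,8-tetramethylchroman-2-yl]ethyl}zinc iodide F4. This is coupled with 20 under Negishi conditions (Pd(PPh3)4, THF, rt to 50 °C) to give 23.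

3. Step 4. The basic ylide may enolise the methyl ketone of the opened lactol or leave the substrate resting as the closed lactolate, so that methylenation stalls. The fallback is a two-stage Peterson olefination that sets out from 6 and returns at 8. Addition of Me3SiCH2MgCl in the presence of CeCl3 (THF, −78 °C to rt), a weakly basic nucleophile, to the open form of 6 gives 4-[5-(tert-butyldimethylsilyloxy)-2-hydroxy-3,4,6-trimethylphenyl]-2-methyl-1-(trimethylsilyl)butan-2-ol F5. Base-induced syn elimination (KH, THF, 0 °C to rt) then gives 8; acid is avoided because it would close the tertiary carbinol onto the phenol.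

**Further compounds**

F1 | step 5 | (S)-2-(6-hydroxy-2,5,7,8-tetramethylchroman-2-yl)acetic acid | OC(=O)C[C@]1(C)CCc2c(C)c(O)c(C)c(C)c2O1
F2 | step 5 | (S)-1-phenylethylammonium (S)-2-(6-hydroxy-2,5,7,8-tetramethylchroman-2-yl)acetate | C[C@H]([NH3+])c1ccccc1.[O-]C(=O)C[C@]1(C)CCc2c(C)c(O)c(C)c(C)c2O1
F3 | step 5 | methyl (S)-2-(6-hydroxy-2,5,7,8-tetramethylchroman-2-yl)acetate | COC(=O)C[C@]1(C)CCc2c(C)c(O)c(C)c(C)c2O1
F4 | step 11 | (S)-{2-[6-(tert-butyldimethylsilyloxy)-2,5,7,8-tetramethylchroman-2-yl]ethyl}zinc iodide | I[Zn]CC[C@]1(C)CCc2c(C)c(O[Si](C)(C)C(C)(C)C)c(C)c(C)c2O1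
F5 | step 4 | 4-[5-(tert-butyldimethylsilyloxy)-2-hydroxy-3,4,6-trimethylphenyl]-2-methyl-1-(trimethylsilyl)butan-2-ol | C[Si](C)(C)CC(C)(O)CCc1c(C)c(O[Si](C)(C)C(C)(C)C)c(C)c(C)c1O
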